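**Plan**

- Retrosynthesis: the two malonate C(=O)–O15 bonds are cut first (malonic acid plus two copies of labda-7,13E-dien-15-ol), then the O–acetyl bond of the corresponding acetate, then C11–C12 and C15–O in one operation (drim-7-en-11-yl iodide, isoprene, acetate), and last C11–I, the C11–C12 carboxyl bond and the C8–O lactone bond, back to (+)-sclareolide.
- Enabling feature: C12–C13(C16)=C14–C15 is exactly one isoprene unit held between C11 and the ester oxygen, with an E C13=C14 alkene in the middle. The side chain is therefore a 1,4-adduct of isoprene on the drimane rings A/B.
- Forward: no ring is formed. The trans-decalin comes intact from sclareolide; the lactone is opened with dehydration to C7=C8, C12 is excised as CO2 with C11–I formation, the C5 unit is inserted between C11 and acetate, and after deacetylation two alcohols are joined through malonic acid.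
- Stereochemistry: C5, C9 and C10 (5α-H, 9α-H, 10β-CH3) are those of sclareolide and are never touched; C8 becomes sp2; the 13E geometry is set in the key step from s-trans isoprene.

Key step: step 4

Remark: labdane numbering is used throughout. The target string is read as the malonic diester of two identical normal-series labda-7,13E-dien-15-ol units, which is what both halves of the SMILES encode.

Step 1
Reactants: 1 (+)-sclareolide
Product: 2 methyl 13,14,15,16-tetranorlabd-7-en-12-oate
Conditions: conc. H2SO4 (cat.), MeOH, rt; chromatography on AgNO3-impregnated silica
Reagents that add atoms: methanol, CO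
Why: Acid-catalysed methanolysis opens the lactone by ionising the tertiary C8–O bond and the C8 cation loses a C7 proton (E1 dehydration), which should favour the endocyclic trisubstituted alkene, while esterification blocks relactonisation; the accompanying Δ8(9) and Δ8(17) isomers are removed on AgNO3-silica and C5, C9 and C10 are not involved.

Step 2
Reactants: 2 methyl 13,14,15,16-tetranorlabd-7-en-12-oate
Product: 3 13,14,15,16-tetranorlabd-7-en-12-oic acid
Conditions: KOH (3 equiv), MeOH/H2O, 60 °C; then cold 1 M HCl to pH 4
Reagents that add atoms: potassium hydroxide, [K+].[OH-]
Why: Ordinary saponification of an unhindered methyl ester, followed by cold acidification only to pH 4 so that the γ,δ-unsaturated acid does not relactonise onto C8.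

Step 3
Reactants: 3 13,14,15,16-tetranorlabd-7-en-12-oic acid
Product: 5 drim-7-en-11-yl iodide, via Barton ester 4 (not isolated)
Conditions: 1-hydroxypyridine-2(1H)-thione (1.2 equiv), DCC (1.2 equiv), DMAP (cat.), CH2Cl2, 0 °C → rt, dark; then CHI3 (2 equiv), hν (tungsten lamp), rt
Reagents that add atoms: iodoform, IC(I)I; 1-hydroxypyridine-2(1H)-thione, ON1C=CC=CC1=S (its atoms are in intermediate 4 only)
Why: DCC acylation of the thiohydroxamic acid gives the Barton ester, whose light-initiated radical chain decarboxylation (Barton decarboxylative iodination) releases the C11 radical, which takes iodine from iodoform faster than it can cyclise onto C7=C8, and the absence of any electrophilic iodine source keeps the alkene and the acid from iodolactonising.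

Step 4
Reactants: 5 drim-7-en-11-yl iodide; 6 isoprene; 7 caesium acetate
Product: 8 labda-7,13E-dien-15-yl acetate
Conditions: Pd(PPh3)4 (10 mol %), CsOAc 7 (3 equiv), isoprene 6 (20 equiv, ca. 3 M), degassed DMA, blue LEDs (450 nm), 25 °C, sealed tube
Reagents that add atoms: none
Why: Proposed new method: blue-light-excited Pd(0) should abstract iodine from the β-branched primary iodide 5, which is too hindered for ionic substitution, to give the C11 radical and Pd(I)–I; the radical adds to the CH2 terminus of isoprene next to the methyl-bearing carbon (C11–C12 bond), the 1,1-disubstituted allyl radical recombines with Pd(I) to a π-allylpalladium(II) species, and acetate opens this at its unsubstituted terminus (C15–O bond) with return of Pd(0). The closest known reaction type is the visible-light palladium-catalysed three-component 1,4-carboamination of 1,3-dienes with unactivated alkyl halides; what is untested is a carboxylate as the terminating nucleophile on isoprene, which is thermodynamically reasonable because ionisation of an allylic acetate by Pd(0)/phosphine lies on the side of the acetate. No ring closes and no stereocentre is created, and C5, C9 and C10 of 5 are remote from the reacting atoms and pass through unchanged. Three selectivities are needed: radical attack at C1 rather than C4 of isoprene, secured only moderately by the more substituted allyl radical; acetate delivery to C15, secured by the steric difference between the primary and the fully substituted allyl terminus and by reversibility, which returns any tertiary acetate to the π-allyl pool; and E geometry at C13=C14, inherited from s-trans isoprene and held because syn/anti exchange at C13 would require a tertiary σ-palladium species. The homoallylic C11 radical could close 3-exo onto C7=C8 and reopen with ring expansion (1,2-vinyl shift), so isoprene is kept at about 3 M to make bimolecular capture the faster path.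

Step 5
Reactants: 8 labda-7,13E-dien-15-yl acetate
Product: 9 labda-7,13E-dien-15-ol
Conditions: K2CO3 (0.2 equiv), MeOH, rt
Reagents that add atoms: none
Why: Carbonate-catalysed transesterification with methanol (Zemplén-type deacetylation) removes the primary allylic acetate without touching the alkenes or any stereocentre.

Step 6
Reactants: 9 labda-7,13E-dien-15-ol (2.1 equiv); 10 malonic acid
Product: 11 bis(labda-7,13E-dien-15-yl) malonate (CNP0113044.1)
Conditions: DCC (2.2 equiv), DMAP (0.2 equiv), CH2Cl2/THF, 0 °C → rt
Reagents that add atoms: none
Why: Steglich esterification (DCC, catalytic DMAP) acylates the primary allylic alcohol twice under neutral conditions that spare the trisubstituted alkenes and the ionisable allylic C15–O bonds, the alcohol being used in slight excess to drive the second acylation.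

**Compound list**

1 | (+)-sclareolide (8α,12-olide; 5α-H, 9α-H, 10β-CH3, 8β-CH3) | C[C@@]12CC[C@H]3C(C)(C)CCC[C@]3(C)[C@H]1CC(=O)O2 | starting material
2 | methyl 13,14,15,16-tetranorlabd-7-en-12-oate (CH2CO2Me on C9, C7=C8; 5α-H, 9α-H, 10β-CH3) | CC1=CC[C@H]2C(C)(C)CCC[C@]2(C)[C@H]1CC(=O)OC | intermediate
3 | 13,14,15,16-tetranorlabd-7-en-12-oic acid | CC1=CC[C@H]2C(C)(C)CCC[C@]2(C)[C@H]1CC(=O)O | intermediate
4 | 2-thioxopyridin-1(2H)-yl 13,14,15,16-tetranorlabd-7-en-12-oate (Barton ester of 3) | CC1=CC[C@H]2C(C)(C)CCC[C@]2(C)[C@H]1CC(=O)ON3C=CC=CC3=S | intermediate
5 | drim-7-en-11-yl iodide (11-iododrim-7-ene; CH2I on C9; 5α-H, 9α-H, 10β-CH3) | CC1=CC[C@H]2C(C)(C)CCC[C@]2(C)[C@H]1CI | intermediate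
6 | isoprene | C=CC(C)=C | starting material
7 | caesium acetate | CC(=O)[O-].[Cs+] | starting material
8 | labda-7,13E-dien-15-yl acetate | CC1=CC[C@H]2C(C)(C)CCC[C@]2(C)[C@H]1CC/C(C)=C/COC(C)=O | intermediate
9 | labda-7,13E-dien-15-ol | CC1=CC[C@H]2C(C)(C)CCC[C@]2(C)[C@H]1CC/C(C)=C/CO | intermediate
10 | malonic acid | OC(=O)CC(=O)O | starting material
11 | bis(labda-7,13E-dien-15-yl) malonate (CNP0113044.1) | CC1=CC[C@H]2C(C)(C)CCC[C@]2(C)[C@H]1CC/C(C)=C/COC(=O)CC(=O)OC/C=C(\C)CC[C@H]1C(C)=CC[C@H]2C(C)(C)CCC[C@]12C | target

**Step count**

Total step count: 6. Longest linear sequence: 6 steps (1 → 2 → 3 → 5 → 8 → 9 → 11).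

**Steps most likely to fail**

First, step 4, the step with a proposed new method. Several processes could defeat it:
- acetate may fail to intercept the π-allyl intermediate, so that β-hydride loss to a triene takes over;
- the radical may attack the wrong isoprene terminus;
- the C11 radical may undergo the ring-expanding vinyl shift before it meets isoprene;
- reversible ionisation of the product may erode the E geometry.

The fallback uses known chemistry, sets out from iodide 5 and returns at alcohol 9, bypassing 8. A tin-free Giese addition of 5 to methyl vinyl ketone in excess ((TMS)3SiH, AIBN, toluene, 80 °C) should form C11–C12 and give 14,15-dinorlabd-7-en-13-one F1. Horner–Wadsworth–Emmons olefination of this methyl ketone with triethyl phosphonoacetate and NaH in THF should then give ethyl labda-7,13E-dien-15-oate F2, the E isomer being separated from the minor Z isomer by chromatography. DIBAL-H reduction in CH2Cl2 at −78 °C would deliver 9.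

Second, step 1. Proton loss from the C8 cation may be poorly regioselective, and continued acid exposure may move the double bond on to the tetrasubstituted position, leaving a mixture that is hard to separate. The fallback sets out from 1 and returns at 2. The lactone is opened with KOH in MeOH and the carboxylate alkylated with iodomethane in DMF to give methyl 8α-hydroxy-13,14,15,16-tetranorlabdan-12-oate F3. Kinetic dehydration of this equatorial tertiary alcohol with SOCl2/pyridine at −78 °C should favour the exocyclic alkene, methyl 13,14,15,16-tetranorlabd-8(17)-en-12-oate F4. A cobalt-hydride hydrogen-atom-transfer isomerisation (Co(salen)Cl cat., PhSiH3 cat., benzene, rt) would then move the double bond one position into the ring, with hydrogen abstraction expected at the accessible C7 methylene rather than the shielded C9 methine, to give 2.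

Third, step 6. Double activation of malonic acid may stall after the first acylation or drain into N-acylurea and ketene-derived by-products, consuming the alcohol. The fallback sets out from 9 and returns at 11. Heating 9 with Meldrum's acid in toluene at 100 °C should open the dioxanedione, with loss of acetone, to hydrogen labda-7,13E-dien-15-yl malonate F5. This single acid is then esterified with a second equivalent of 9 (DCC, DMAP, CH2Cl2, 0 °C → rt) to give 11.

**Further compounds**

F1 | step 4 | 14,15-dinorlabd-7-en-13-one | CC1=CC[C@H]2C(C)(C)CCC[C@]2(C)[C@H]1CCC(C)=O
F2 | step 4 | ethyl labda-7,13E-dien-15-oate | CC1=CC[C@H]2C(C)(C)CCC[C@]2(C)[C@H]1CC/C(C)=C/C(=O)OCC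
F3 | step 1 | methyl 8α-hydroxy-13,14,15,16-tetranorlabdan-12-oate | C[C@@]1(O)CC[C@H]2C(C)(C)CCC[C@]2(C)[C@H]1CC(=O)OC
F4 | step 1 | methyl 13,14,15,16-tetranorlabd-8(17)-en-12-oate | C=C1CC[C@H]2C(C)(C)CCC[C@]2(C)[C@H]1CC(=O)OC
F5 | step 6 | hydrogen labda-7,13E-dien-15-yl malonate | CC1=CC[C@H]2C(C)(C)CCC[C@]2(C)[C@H]1CC/C(C)=C/COC(=O)CC(=O)O
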